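The amounts stood at 0.010 M of electrophile, 9.50 mM of nucleophile and 3.00 mM of free base, and I had to decide whether that much free base would do for the next run or whether to charge more.

| setting | cedar | larch | alder | flask |
|---|---|---|---|---|
| electrophile | 0.014 M (fed, over 10 min) | 0.022 M (fed, over 10 min) | 0.010 M (fed, over 10 min) | 0.010 M (fed, over 10 min) |
| nucleophile | 9.5 mM | 9.5 mM | 4.8 mM | 9.50 mM |
| free base | 3 mM | 3 mM | 3 mM | 3.00 mM |
| remark | run made earlier | run made earlier | run made earlier |  |
| time |  |  |  | 10 min |

| run | time / min | electrophile / % | target / % |
|---|---|---|---|
| cedar | 2.50 | 25 | 3 |
| cedar | 5.00 | 44 | 3 |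
| cedar | 8.00 | 66 | 14 |
| cedar | 10.0 | 75 | 19 |
| larch | 1.33 | 11 | 0 |
| larch | 4.00 | 38 | 4 |
| larch | 6.00 | 51 | 8 |
| larch | 10.0 | 81 | 15 |
| alder | 0.833 | 10 | 0 |
| alder | 2.00 | 22 | 2 |
| alder | 4.00 | 36 | 4 |
| alder | 10.0 | 87 | 11 |

(scatter of a reading: 1.5 percentage points)

- part of the electrophile that has reacted at 10 min
- share of the unused nucleophile that is free and not bound as protonated nucleophile, at 10 min

- candidate steps: acid set free + free base <-> salt of the base; electrophile + nucleophile -> acid set free + target; nucleophile + target -> over-reaction product; electrophile -> decomposition product; nucleophile + acid set free <-> protonated nucleophile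
- percentages count the whole charge, also what has not yet gone in
- the earlier runs do not show how much of nucleophile is bound; that part of a forecast is a guess

The feed ends at 10 min, so what has reacted by then is the charge less the electrophile found. A portion fed steadily sits in the flask for about 5.00 min on average. As a rough form, not a law, I wrote the surviving share as exp(−h·N), with N the nucleophile charged, and let h take up whatever fall of nucleophile happens during the run. I read h from alder, whose acid set free in all, counted as the electrophile reacted, 1.30 mM, stayed below its 3 mM of free base. Cedar and larch ended with 3.50 mM and 4.18 mM, past their base, so I set them aside. The logarithm of charge over survivor, divided by alder's nucleophile, gave 0.0290 /mM, a reading that carries the scatter of 1.5 percentage points.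

For this flask that made 24.1% reacted, so 2.41 mM of acid set free in all, bound forms counted. Divided by the free base charged, this gives 0.803, which I call the base load, the acid set free in all per unit of free base charged. It stayed under one, so I left the free base as it was.

The forecast gave 24% (20% to 29%) for c and 93% (72% to 100%) for fr, with the words “Nucleophile binding is a guess, but mostly free”.

The flask gave c = 24.3% and fr = 99.8%, the latter 6.8 points above the forecast. At 10.0 min protonated nucleophile stood in this flask at 9.82 × 10⁻⁶ M. With the flask's own c the base load is 0.810, and 19.3% of the free base was still free.

    acid set free + free base ⇌ salt of the base, settled at all times (K = 7.40 × 10⁶ /M)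
    electrophile + nucleophile → acid set free + target (k = 7.50 /M/min)
    nucleophile + target → over-reaction product (k = 11.0 /M/min)
    electrophile → decomposition product (k = 2.00 × 10⁻⁵ /min)
    nucleophile + acid set free ⇌ protonated nucleophile, settled at all times (K = 2700 /M)

For a neighbouring flask, the same but with 0.024 M of nucleophile, the same h gives a base load of 1.67, which reckons 2.01 mM of acid past the free base charged and onto nucleophile. That flask gave c = 47.0%, 0.00167 M of protonated nucleophile and fr = 90.2%.

The data are calculated for substances that don't exist; scatter was added.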